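## Retrosynthetic overview
1. The 7-OH is carried as an acetate, and the 5'-(E)-3-methylbuta-1,3-dienyl group comes from a Stille coupling of a 5'-bromide.
2. The 3'-prenyl group comes from an aromatic Claisen [3,3]-sigmatropic rearrangement (the key C–C bond) of a 4'-O-(1,1-dimethylallyl) ether. That ether is made by Lindlar reduction of the 1,1-dimethylpropargyl ether. A 3'-Br blocks one ortho position so the rearrangement goes to C5'.
3. The whole skeleton and the C2 (S) stereocenter come from (2S)-naringenin, so no ring is built and C2 is never touched.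
4. The B-ring is functionalised in the order Br, then Claisen, then OMe, then Stille.

Assumption: (2S)-naringenin, obtained from citrus naringin, is bought. The target is (2S): the SMILES gives S, the same configuration as natural naringenin.

## Route

**Step 1**
Reactants: 1, 2-methylbut-1-en-3-yne
Product: 2, (E)-tributyl(3-methylbuta-1,3-dien-1-yl)stannane
Conditions: Bu3SnH, Pd(PPh3)2Cl2 (cat.), THF, 0 °C → rt
Reagents that add atoms: tributyltin hydride, [SnH](CCCC)(CCCC)CCCC
Why: Pd-catalysed hydrostannation of the terminal alkyne is syn and anti-Markovnikov, so it gives the terminal (E)-vinylstannane and sets the E diene geometry.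

**Step 2**
Reactants: 3, (2S)-naringenin
Product: 4, (2S)-7-O-acetylnaringenin
Conditions: Ac2O (1.05 equiv), NaHCO3, acetone, 0 °C → rt
Reagents that add atoms: acetic anhydride, CC(=O)OC(C)=O
Why: 7-OH is the most acidic phenol (pKa about 7), and the 5-OH is H-bonded to C4=O. Acetylation is therefore selective, and the acetate also deactivates ring A toward the next step. C2 is untouched and the conditions are only weakly basic.

**Step 3**
Reactants: 4
Product: 5, (2S)-7-O-acetyl-3'-bromonaringenin
Conditions: NBS (1.05 equiv), i-Pr2NH (0.1 equiv), CH2Cl2, −10 → 0 °C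
Reagents that add atoms: N-bromosuccinimide, O=C1CCC(=O)N1Br
Why: the N-bromoamine gives phenol-directed ortho-selective electrophilic bromination. Para is blocked, and one equivalent gives the mono-bromide. No stereocenter is affected.

**Step 4**
Reactants: 5
Product: 6, 4'-O-(2-methylbut-3-yn-2-yl) ether
Conditions: 3-chloro-3-methylbut-1-yne (3 equiv), CuI (10 mol %), i-Pr2NEt, MeCN, 0 °C → rt
Reagents that add atoms: 3-chloro-3-methylbut-1-yne, C#CC(C)(C)Cl
Why: Cu-acetylide-mediated propargylic etherification of the 4'-phenol. A hindered amine base is used so the 7-OAc and C2 survive.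

**Step 5**
Reactants: 6
Product: 7, 4'-O-(2-methylbut-3-en-2-yl) ether
Conditions: H2 (1 atm), Lindlar catalyst, quinoline, EtOAc, rt
Reagents that add atoms: hydrogen, [H][H]
Why: Lindlar semi-hydrogenation reduces the terminal alkyne to the 1,1-dimethylallyl ether. Ar–Br, the ketone, the acetate and the stereocenter are untouched.

**Step 6**
Reactants: 7
Product: 8, (2S)-7-O-acetyl-3'-bromo-5'-prenylnaringenin (4'-OH free)
Conditions: PhMe, 110 °C, sealed tube, BHT (cat.), solid NaHCO3
Reagents that add atoms: none
Why: aromatic Claisen [3,3]-sigmatropic rearrangement through a chair transition state moves the tertiary allyl group to the ortho carbon as a primary prenyl (CH2–CH=CMe2). Only C5' is free, and tautomerisation restores the arene. It is neutral and thermal, so C2 is not epimerised.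

**Step 7**
Reactants: 8
Product: 9, 4'-O-methyl ether (3'-bromo-5'-prenyl, 7-OAc)
Conditions: TMSCHN2 (2 equiv), i-Pr2NEt, MeCN/MeOH 9:1, 0 °C → rt
Reagents that add atoms: trimethylsilyldiazomethane, C[Si](C)(C)[CH-][N+]#N
Why: the mildly acidic, hindered 4'-phenol is O-methylated under near-neutral conditions. The chelated 5-OH and the 7-OAc are untouched.

**Step 8**
Reactants: 9 and 2
Product: 10, (2S)-7-O-acetyl-4'-methoxy-3'-prenyl-5'-[(E)-3-methylbuta-1,3-dienyl]naringenin
Conditions: Pd(PPh3)4 (5 mol %), CuI (10 mol %), BHT (cat.), DMF, 60 °C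
Reagents that add atoms: stannane 2 is the coupling partner (SMILES in the list below)
Why: Stille cross-coupling under neutral conditions, with the Cu effect to speed transmetallation, retains the E alkene geometry. It avoids aqueous base, which would open the flavanone to the chalcone and racemise C2.

**Step 9**
Reactants: 10
Product: 11, target
Conditions: NH4OAc (10 equiv), MeOH/H2O 9:1, 40 °C
Reagents that add atoms: none (water/methanol act as solvent and nucleophile; only the acetyl group is lost)
Why: the aryl acetate of the acidic 7-OH is chemoselectively cleaved by near-neutral ammonium acetate. The diene, prenyl, ketone and C2 are not touched.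

## Compound list
1 | 2-methylbut-1-en-3-yne | C=C(C)C#C | starting material
2 | (E)-tributyl(3-methylbuta-1,3-dien-1-yl)stannane | C=C(C)/C=C/[Sn](CCCC)(CCCC)CCCC | intermediate (coupling partner)
3 | (2S)-naringenin | Oc1ccc([C@@H]2CC(=O)c3c(O)cc(O)cc3O2)cc1 | starting material
4 | (2S)-7-O-acetylnaringenin | Oc1ccc([C@@H]2CC(=O)c3c(O)cc(OC(C)=O)cc3O2)cc1 | intermediate
5 | (2S)-7-O-acetyl-3'-bromonaringenin | Oc1ccc([C@@H]2CC(=O)c3c(O)cc(OC(C)=O)cc3O2)cc1Br | intermediate
6 | 4'-O-(2-methylbut-3-yn-2-yl) ether of 5 | C#CC(C)(C)Oc1ccc([C@@H]2CC(=O)c3c(O)cc(OC(C)=O)cc3O2)cc1Br | intermediate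
7 | 4'-O-(2-methylbut-3-en-2-yl) ether of 5 | C=CC(C)(C)Oc1ccc([C@@H]2CC(=O)c3c(O)cc(OC(C)=O)cc3O2)cc1Br | intermediate
8 | (2S)-7-O-acetyl-3'-bromo-5'-prenylnaringenin | CC(C)=CCc1cc([C@@H]2CC(=O)c3c(O)cc(OC(C)=O)cc3O2)cc(Br)c1O | intermediate
9 | 4'-O-methyl ether of 8 | CC(C)=CCc1cc([C@@H]2CC(=O)c3c(O)cc(OC(C)=O)cc3O2)cc(Br)c1OC | intermediate
10 | (2S)-7-O-acetyl-4'-methoxy-3'-prenyl-5'-[(E)-3-methylbuta-1,3-dienyl]flavanone | C=C(C)/C=C/c1cc([C@@H]2CC(=O)c3c(O)cc(OC(C)=O)cc3O2)cc(CC=C(C)C)c1OC | intermediate
11 | (2S)-5,7-dihydroxy-4'-methoxy-3'-(3-methylbut-2-enyl)-5'-[(E)-3-methylbuta-1,3-dienyl]flavanone | C=C(C)/C=C/c1cc([C@@H]2CC(=O)c3c(O)cc(O)cc3O2)cc(CC=C(C)C)c1OC | target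

## Totals
Total steps: 9, including the one-step preparation of the stannane.
Longest linear sequence: 8 steps (naringenin → target).

## Three steps most likely to fail
1. **Step 3, B-ring monobromination.** The electron-rich A-ring C6/C8 positions can compete with the 4'-phenol.
   Fallback: drop halogenation and install prenyl on both ortho positions by two Claisen cycles from 4'-OH. Then convert one prenyl into the diene by DDQ dehydrogenation (benzylic/allylic hydride abstraction, then loss of a methyl proton).
2. **Step 6, Claisen of the tertiary allyl aryl ether.** It can fragment to the phenol plus isoprene, or the flavanone can epimerise on heating.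
   Fallback: use a plain 4'-O-allyl Claisen, then convert the ortho-allyl group to prenyl by cross-metathesis with 2-methyl-2-butene (Grubbs II).
3. **Step 8, Stille coupling of the isoprenyl-type diene stannane.** The diene can polymerise, the yield may be poor, and there is a risk of C2 racemisation.
   Fallback: switch to a Suzuki coupling of the (E)-dienyl pinacol boronate (from catecholborane hydroboration of the enyne) under anhydrous CsF/Pd(dppf)Cl2 conditions.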